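# Sophoraisoflavone A by closure of ring C through copper-catalysed enol O-arylation

## The problem

Sophoraisoflavone A (17) is an isoflavone: a benzo-fused pyran-4-one (rings A and C) carrying at C3 an aryl ring B, which is fused at C2'–C3' to a 2,2-dimethyl-2H-pyran (ring D) whose oxygen O1'' sits on C2'. Hydroxyl groups stand free at C5, C7 and C4'. The molecule has no stereocentre, so nothing has to be relayed and every selectivity question is one of regiochemistry. Ring D must be built through the 2'-oxygen, the one ortho to the inter-ring bond, although in a 2,4-dioxygenated ring B precursor the 4-oxygen is the more reactive one; the C3–C1' bond is also hindered, lying between the C4 carbonyl and O1''. The fragile elements are the styrene-type C3''=C4'' double bond of ring D (hydrogenation, electrophiles, strong acid), the tertiary allylic aryl ether at C2'', the electron-rich ring A, and C2 of the pyranone, which adds nucleophiles with ring opening. This excludes benzyl ethers that need hydrogenolysis and any Lewis-acid acylation of ring A once ring D is present. The feature to exploit is that O1 links the arene carbon C8a to C2, while C2, C3 and C4 form the enol of a 2-aryl-3-oxopropanal and C4 is attached to C4a, ortho to C8a. A bromine on C8a therefore lies ortho to a ketone and within reach of the enol oxygen through a six-membered ring.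

## Retrosynthesis

**17 from 16.** The last cut removes three O–CH2OCH3 acetal bonds. One kind of protecting group on all three phenols is preferred over a mixed set. Methoxymethyl ethers survive base, heat and copper and leave in dilute acid; benzyl ethers would cost the C3''=C4'' bond on hydrogenolysis, and silyl ethers would not survive hot carbonate. The forward step needs acid mild enough to spare the chromene.

**16 from 15 (key cut).** The O1–C8a aryl ether bond of ring C is cut, which opens ring C to the chelated enol 15 with bromine on the future C8a. The neighbouring cut O1–C2 is the classical one, but it needs a free ortho phenol on a deoxybenzoin, and such ketones are usually made by Lewis-acid acylation of a free polyphenol, which ring D would not tolerate. The cut C3–C1' would demand a 3-halochromone and a hindered ortho-oxygenated arylboron partner, each with extra functionalisation steps. With O1–C8a made last, ring A enters as an electrophile at both C4 and C8a, with no free phenol and all oxygens protected alike. Compound 15 is one ring simpler than 16. The forward reaction must arylate oxygen rather than carbon and must not touch the chromene or the acetals.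

**15 from 7 and 12.** The C3–C4 bond is cut, giving arylacetaldehyde 7 as the nucleophile (through its enamine 13) and aroyl chloride 12 as the electrophile; the vinylogous amide 14 is hydrolysed to 15 without isolation of 13 or 14. Cutting C2–C3 instead (formylation of a deoxybenzoin) only postpones the problem, since the deoxybenzoin would need a benzylic organometallic of the electron-rich ring B. The chosen cut uses the natural polarity of both partners and joins two fragments of similar size. The forward reaction must achieve C-acylation between two crowded centres and hydrolyse 14 without loss of acetals.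

**12 from 8.** The acyl carbon C4 is traced through acid 11 and aldehyde 10 to phenolic aldehyde 9, and the C4–C4a bond is cut by formylation of bromoresorcinol 8. Formylation is placed before protection because the chlorophosphorus reagent would not spare acetals; the position para to one hydroxyl and ortho to the other (and to bromine) is the normal site of attack on a 5-substituted resorcinol. The acid chloride must be made without liberating hydrogen chloride.

**7 from 5.** The C2–C3 bond is cut: aldehyde 5 is homologated by one carbon through enol ether 6. This is shorter than reduction, halide formation, cyanide displacement and partial reduction. It asks only that the enol ether be hydrolysed faster than the aryl acetal.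

**5 from 1 and 3.** Ring D is cut at O1''–C2'' and C3'–C4''. Aryl propargyl ether 4 rearranges thermally to the chromene, and 4 comes from phenol 2 and tertiary chloride 3. Phenol 2 comes from 1 by protecting the more reactive 4-hydroxyl, so that the chelated 2-hydroxyl is the only one left to alkylate; with O4 free the pyran would form on the wrong oxygen. The sigmatropic step has only one free ortho position (C3), so its regiochemistry is not in question.

## Roads not taken

**Alternative 1:** The cut passes through ring B itself (C1'–C2', C2'–C3', C4'–C5', C5'–C6'), leaving the chromone-bearing diazo enone A2 and the siloxyalkyne A3. On irradiation A2 would undergo Wolff rearrangement to a vinylketene, which adds A3 in a [2+2] sense; ring opening, 6π-electrocyclisation and tautomerisation (Danheiser benzannulation) give phenol A1.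
- Merits: the whole C1'–C4' substitution pattern is written in one step with mechanism-fixed regiochemistry, and O2' arrives free while O4' is silylated, which is exactly the differentiation ring D needs.
- Weak points: A1 still lacks ring D (oxidative cyclisation of the prenyl phenol is needed), and its benzyl ethers cannot be removed by hydrogenolysis once C3''=C4'' exists. A2 needs a multistep build-up on a preformed chromone that absorbs in the same UV region and is electrophilic at C2. A3 needs ynolate chemistry.
- Comparison: in its handling of ring B regiochemistry this road is better than the chosen one, which relies on alkylating a chelated phenol and on a hot Claisen step. The chosen plan sets against it commercial aromatic building blocks, only thermal and ionic steps, one protecting group type, and a ring D that is complete at step 3.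

**Alternative 2:** The cut is the C2'–O1'' bond. Ring B is dearomatised at C1' as the 4-methoxycyclohexadienone A5, obtained by oxidation of phenol A6 in methanol; the tertiary alkoxide of the side chain adds to C2' in a 6-endo oxa-Michael step, and acid then expels methanol to give chroman A4.
- Merits: the 2'-oxygen is introduced late on a simple 4'-hydroxy-3'-alkyl isoflavone, so no 2'-oxygenated ring B precursor is needed, and the tether alone decides between C2' and C6'.
- Weak points: a tertiary alkoxide is a poor and reversible Michael donor. The acid used for rearomatisation invites dienone–phenol rearrangement, with migration of the chromonyl group from the quaternary C1'. The product is a chroman, so the C3''=C4'' bond must still be introduced by dehydrogenation next to a free phenol.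
- Comparison: this road has the simpler ring B precursor and avoids both the chelated-phenol alkylation and the high-temperature rearrangement. Its redox economy is poorer (one oxidation before and one after the key step), and it does not deliver the chromene, which the chosen plan carries from step 3 through base-only chemistry.

**Alternative 3:** The cut is C3'–C4''. The 2'-O-(1,1-dimethylpropargyl) ether A8 would cyclise under Ph3PAuNTf2, C3' attacking the gold-activated terminal alkyne carbon in a 6-endo hydroarylation to give chromene A7.
- Merits: it is catalytic and runs near room temperature, only one ortho position is free, and a late common intermediate could serve several pyrano- and prenyl-isoflavones.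
- Weak points: A8 requires etherification of a hindered 2'-hydroxyl with a tertiary propargylic electrophile on an isoflavone carrying three other phenols, hence a mixed protecting group array. A cationic gold catalyst meets acetals, a chelating 5-hydroxy ketone and an ionisable tertiary aryl ether. The isoflavone core of A8 must still be assembled, so no steps are saved.
- Comparison: this road forms the same pyran bond by the same logic as steps 2 and 3, and the gold step is clearly milder than a 180 °C rearrangement. The chosen plan sets against it that the rearrangement is done on a simple benzaldehyde where nothing is sensitive, and that all phenols carry the same group and are released in one step.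

Key step: step 11

## Route

Remark on the chemistry: the target has no stereocentre. Enol ether 6 is carried as an E/Z mixture because both isomers hydrolyse to 7, and 15 is drawn as its chelated Z enol although it reacts as the delocalised enolate.

Step 1
Reactants: 1 2,4-dihydroxybenzaldehyde
Product: 2 2-hydroxy-4-(methoxymethoxy)benzaldehyde
Conditions: MOMCl (1.1 equiv), K2CO3, acetone, 0 °C → rt
Reagents that add atoms: chloromethyl methyl ether, COCCl
Why: Williamson etherification; the 2-hydroxyl is hydrogen-bonded to the aldehyde and is the weaker nucleophile, so the 4-hydroxyl should react selectively, and this group is also the final protection of O4'.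

Step 2
Reactants: 2 2-hydroxy-4-(methoxymethoxy)benzaldehyde, 3 3-chloro-3-methylbut-1-yne
Product: 4 4-(methoxymethoxy)-2-[(2-methylbut-3-yn-2-yl)oxy]benzaldehyde
Conditions: DBU, CuCl2·2H2O (cat.), MeCN, 0 °C → rt
Reagents that add atoms: none
Why: Copper-catalysed propargylic etherification; the copper acetylide of 3 ionises the tertiary chloride to an allenylidene-type electrophile that the phenoxide captures at the tertiary carbon, so no SN2 attack at a tertiary centre is needed, and DBU breaks the chelate of the phenol.

Step 3
Reactants: 4 4-(methoxymethoxy)-2-[(2-methylbut-3-yn-2-yl)oxy]benzaldehyde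
Product: 5 5-(methoxymethoxy)-2,2-dimethyl-2H-chromene-8-carbaldehyde
Conditions: PhNEt2, 180 °C
Reagents that add atoms: none
Why: Aromatic propargyl Claisen rearrangement to C3 (the only free ortho position), then enolisation, [1,5]-hydrogen shift and 6π-oxa-electrocyclisation of the o-quinone methide close ring D; the basic solvent protects the acetal.

Step 4
Reactants: 5 5-(methoxymethoxy)-2,2-dimethyl-2H-chromene-8-carbaldehyde
Product: 6 8-(2-methoxyethenyl)-5-(methoxymethoxy)-2,2-dimethyl-2H-chromene (E/Z mixture)
Conditions: Ph3P(CH2OMe)Cl, KOtBu, THF, 0 °C → rt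
Reagents that add atoms: (methoxymethyl)triphenylphosphonium chloride, COC[P+](c1ccccc1)(c1ccccc1)c1ccccc1.[Cl-]
Why: Wittig olefination of a non-enolisable aryl aldehyde with a methoxymethylene ylide; the basic conditions leave the acetal and the chromene untouched, and the alkene geometry is irrelevant.

Step 5
Reactants: 6 8-(2-methoxyethenyl)-5-(methoxymethoxy)-2,2-dimethyl-2H-chromene (E/Z mixture)
Product: 7 2-[5-(methoxymethoxy)-2,2-dimethyl-2H-chromen-8-yl]acetaldehyde
Conditions: 1 M aq HCl, THF, rt
Reagents that add atoms: water, O
Why: Acid-catalysed enol ether hydrolysis (C-protonation, hemiacetal, loss of methanol); enol ethers hydrolyse several orders of magnitude faster than formaldehyde acetals, which should leave a window in which the aryl MOM ether and the chromene double bond survive.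

Step 6
Reactants: 8 5-bromobenzene-1,3-diol
Product: 9 2-bromo-4,6-dihydroxybenzaldehyde
Conditions: POCl3, DMF, MeCN, 0 °C → rt; then H2O, 50 °C
Reagents that add atoms: N,N-dimethylformamide, CN(C)C=O; water, O
Why: Vilsmeier–Haack formylation; as with other 5-substituted resorcinols, the chloroiminium ion should attack para to one hydroxyl and ortho to the other, not the crowded position between the two hydroxyls.

Step 7
Reactants: 9 2-bromo-4,6-dihydroxybenzaldehyde
Product: 10 2-bromo-4,6-bis(methoxymethoxy)benzaldehyde
Conditions: NaH, MOMCl, DMF, 0 °C → rt
Reagents that add atoms: chloromethyl methyl ether, COCCl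
Why: Williamson etherification of both phenoxides; full deprotonation with NaH overcomes the chelation of the ortho hydroxyl, and the aldehyde has no α-hydrogen.

Step 8
Reactants: 10 2-bromo-4,6-bis(methoxymethoxy)benzaldehyde
Product: 11 2-bromo-4,6-bis(methoxymethoxy)benzoic acid
Conditions: NaClO2, NaH2PO4, 2-methylbut-2-ene, t-BuOH–H2O, rt
Reagents that add atoms: sodium chlorite, [Na+].[O-]Cl=O
Why: Pinnick oxidation; the buffered medium spares the acetals, and the alkene scavenges hypochlorous acid before it can chlorinate the electron-rich ring.

Step 9
Reactants: 11 2-bromo-4,6-bis(methoxymethoxy)benzoic acid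
Product: 12 2-bromo-4,6-bis(methoxymethoxy)benzoyl chloride
Conditions: 1-chloro-N,N,2-trimethylprop-1-en-1-amine, CH2Cl2, 0 °C → rt; used at once
Reagents that add atoms: 1-chloro-N,N,2-trimethylprop-1-en-1-amine, CC(C)=C(Cl)N(C)C
Why: Acid chloride formation with an α-chloroenamine gives only a neutral amide as by-product, so no hydrogen chloride is released that could cleave the ortho acetal; immediate use limits decomposition.

Step 10
Reactants: 7 2-[5-(methoxymethoxy)-2,2-dimethyl-2H-chromen-8-yl]acetaldehyde, 12 2-bromo-4,6-bis(methoxymethoxy)benzoyl chloride
Product: 15 (Z)-1-[2-bromo-4,6-bis(methoxymethoxy)phenyl]-3-hydroxy-2-[5-(methoxymethoxy)-2,2-dimethyl-2H-chromen-8-yl]prop-2-en-1-one, via pyrrolidine enamine 13 (not isolated), via enaminone 14 (not isolated)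
Conditions: pyrrolidine (1.05 equiv), 4 Å MS, CH2Cl2, 0 °C → rt; then Et3N, 12, 0 °C → rt; then 1 M aq HCl, THF, rt
Reagents that add atoms: water, O
Why: Stork enamine acylation; 7 condenses to the conjugated E enamine 13, whose β-carbon is acylated by 12 (which ionises readily to an acylium ion stabilised by its ortho and para alkoxy groups, avoiding a crowded tetrahedral intermediate), and Et3N removes the α-proton to give vinylogous amide 14. Brief aqueous acid exchanges pyrrolidine for hydroxyl to leave the chelated enol 15, with the acetals surviving on the same kinetic grounds as in step 5.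

Step 11
Reactants: 15 (Z)-1-[2-bromo-4,6-bis(methoxymethoxy)phenyl]-3-hydroxy-2-[5-(methoxymethoxy)-2,2-dimethyl-2H-chromen-8-yl]prop-2-en-1-one
Product: 16 5,7-bis(methoxymethoxy)-3-[5-(methoxymethoxy)-2,2-dimethyl-2H-chromen-8-yl]-4H-chromen-4-one
Conditions: CuI (10 mol%), 1,10-phenanthroline (20 mol%), Cs2CO3 (2 equiv), DMF, 90 °C, argon
Reagents that add atoms: none
Why: Intramolecular Ullmann-type O-arylation. Cs2CO3 converts the acidic enol into the delocalised 1,3-dicarbonyl enolate, which binds phenanthroline-ligated monovalent copper; the C–Br bond ortho to the ketone is then activated at copper (oxidative addition to an aryl species of trivalent copper, helped by the neighbouring carbonyl), and C–O reductive elimination forms O1–C8a and returns monovalent copper. The closest known reaction type is the copper-catalysed cyclisation of enolisable 1-(2-haloaryl)-1,3-dicarbonyl compounds to chromones and flavones, applied here to an α-formyl deoxybenzoin. Ring C closes as a six-membered ring, formally 6-exo-trig at the arene carbon (the breaking C–Br bond lies outside the new ring), through a seven-membered copper chelate. No stereocentre is formed. The selectivity needed is O- over C-arylation and formyl-oxygen over ketone-oxygen attack; C3 and the ketone oxygen could reach C8a only through four-membered rings, so ring size leaves the formyl-derived oxygen as the only nucleophile. Enolate geometry is no obstacle, because rotation about C2–C3 in the delocalised anion interconverts the E and Z forms and cyclisation drains the Z form. The medium is basic, anhydrous and non-oxidising, so the chromene double bond and the three acetals should be untouched, and exclusion of water suppresses retro-Claisen loss of the formyl group.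

Step 12
Reactants: 16 5,7-bis(methoxymethoxy)-3-[5-(methoxymethoxy)-2,2-dimethyl-2H-chromen-8-yl]-4H-chromen-4-one
Product: 17 sophoraisoflavone A, 5,7-dihydroxy-3-(5-hydroxy-2,2-dimethyl-2H-chromen-8-yl)-4H-chromen-4-one
Conditions: 3 M aq HCl, MeOH, 50 °C
Reagents that add atoms: none
Why: Acid-catalysed transacetalisation of the three aryl MOM ethers to methanol; dilute acid at moderate temperature is the usual way to unmask pyrano- and prenyl-isoflavones and is expected to spare the chromene, whose nearest phenol cannot cyclise onto it.

## Compound list

1 | 2,4-dihydroxybenzaldehyde | O=Cc1ccc(O)cc1O | starting material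
2 | 2-hydroxy-4-(methoxymethoxy)benzaldehyde | O=Cc1ccc(OCOC)cc1O | intermediate
3 | 3-chloro-3-methylbut-1-yne | C#CC(C)(C)Cl | starting material
4 | 4-(methoxymethoxy)-2-[(2-methylbut-3-yn-2-yl)oxy]benzaldehyde | O=Cc1ccc(OCOC)cc1OC(C)(C)C#C | intermediate
5 | 5-(methoxymethoxy)-2,2-dimethyl-2H-chromene-8-carbaldehyde | O=Cc1ccc(OCOC)c2C=CC(C)(C)Oc12 | intermediate
6 | 8-(2-methoxyethenyl)-5-(methoxymethoxy)-2,2-dimethyl-2H-chromene (E/Z mixture) | COC=Cc1ccc(OCOC)c2C=CC(C)(C)Oc12 | intermediate
7 | 2-[5-(methoxymethoxy)-2,2-dimethyl-2H-chromen-8-yl]acetaldehyde | O=CCc1ccc(OCOC)c2C=CC(C)(C)Oc12 | intermediate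
8 | 5-bromobenzene-1,3-diol | Oc1cc(O)cc(Br)c1 | starting material
9 | 2-bromo-4,6-dihydroxybenzaldehyde | O=Cc1c(Br)cc(O)cc1O | intermediate
10 | 2-bromo-4,6-bis(methoxymethoxy)benzaldehyde | O=Cc1c(Br)cc(OCOC)cc1OCOC | intermediate
11 | 2-bromo-4,6-bis(methoxymethoxy)benzoic acid | OC(=O)c1c(Br)cc(OCOC)cc1OCOC | intermediate
12 | 2-bromo-4,6-bis(methoxymethoxy)benzoyl chloride | ClC(=O)c1c(Br)cc(OCOC)cc1OCOC | intermediate
13 | 1-{(E)-2-[5-(methoxymethoxy)-2,2-dimethyl-2H-chromen-8-yl]ethenyl}pyrrolidine | C1CCN(C1)/C=C/c1ccc(OCOC)c2C=CC(C)(C)Oc12 | intermediate (not isolated)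
14 | 1-[2-bromo-4,6-bis(methoxymethoxy)phenyl]-2-[5-(methoxymethoxy)-2,2-dimethyl-2H-chromen-8-yl]-3-(pyrrolidin-1-yl)prop-2-en-1-one (alkene geometry not fixed) | O=C(c1c(Br)cc(OCOC)cc1OCOC)C(=CN1CCCC1)c1ccc(OCOC)c2C=CC(C)(C)Oc12 | intermediate (not isolated)
15 | (Z)-1-[2-bromo-4,6-bis(methoxymethoxy)phenyl]-3-hydroxy-2-[5-(methoxymethoxy)-2,2-dimethyl-2H-chromen-8-yl]prop-2-en-1-one | O=C(c1c(Br)cc(OCOC)cc1OCOC)/C(=C\O)c1ccc(OCOC)c2C=CC(C)(C)Oc12 | intermediate
16 | 5,7-bis(methoxymethoxy)-3-[5-(methoxymethoxy)-2,2-dimethyl-2H-chromen-8-yl]-4H-chromen-4-one | O=c1c(-c2ccc(OCOC)c3C=CC(C)(C)Oc23)coc2cc(OCOC)cc(OCOC)c12 | intermediate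
17 | sophoraisoflavone A, 5,7-dihydroxy-3-(5-hydroxy-2,2-dimethyl-2H-chromen-8-yl)-4H-chromen-4-one | CC1(C)C=Cc2c(O)ccc(-c3coc4cc(O)cc(O)c4c3=O)c2O1 | target

## Step count and risk

Total step count: 12. Longest linear sequence: 8 steps (steps 1–5 and 10–12). Ring A is prepared in a four-step side branch (steps 6–9).

**Step 11 (key step).** The most likely failure is retro-Claisen loss of the formyl group from the enolate, through attack of carbonate or adventitious hydroxide at the aldehyde carbon, before the C–Br bond is activated. That activation may be slow because the 2,6-disubstituted aroyl group is twisted out of the ring plane and assists the metal poorly. Protodebromination and sequestration of copper as a stable enolate chelate are further drains.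

The fallback gives up the O1–C8a closure for the classical O1–C2 closure. It sets out from enamine 13 (made from 7 as in step 10) and comes back at 17. Purchased 2,4,6-trihydroxybenzaldehyde F1 is converted with NaH and MOMCl into 2,4,6-tris(methoxymethoxy)benzaldehyde F2. Oxidation with NaClO2 under the conditions of step 8 gives 2,4,6-tris(methoxymethoxy)benzoic acid F3, and the chloroenamine of step 9 gives 2,4,6-tris(methoxymethoxy)benzoyl chloride F4. Acylation of 13 with F4 in the presence of Et3N gives the enaminone 2-[5-(methoxymethoxy)-2,2-dimethyl-2H-chromen-8-yl]-3-(pyrrolidin-1-yl)-1-[2,4,6-tris(methoxymethoxy)phenyl]prop-2-en-1-one F5. Treatment with HCl in methanol then cleaves all four acetals; one freed ortho phenol adds to the aminomethylene carbon and expels pyrrolidine, so ring C closes and 17 forms directly.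

**Step 10.** C-acylation may stall because the α-aryl enamine carbon and the 2,6-disubstituted acyl chloride are both crowded. Meanwhile 12 can destroy itself by attack of the ortho acetal oxygen on the acyl carbon with loss of chloromethane, and 13 can be consumed by self-condensation.

The fallback builds the ketone before the formyl group and avoids the acid chloride. It sets out from aldehydes 5 and 10 and comes back at 15. Aldehyde 5 is reduced with NaBH4 in methanol to [5-(methoxymethoxy)-2,2-dimethyl-2H-chromen-8-yl]methanol F6, and MsCl, Et3N and LiCl convert this into 8-(chloromethyl)-5-(methoxymethoxy)-2,2-dimethyl-2H-chromene F7. Insertion with Mg turnings in the presence of ZnCl2 and LiCl gives the benzylic zinc reagent chloro{[5-(methoxymethoxy)-2,2-dimethyl-2H-chromen-8-yl]methyl}zinc F8. In the presence of the MgCl2 so formed, F8 adds to 10 to give racemic 1-[2-bromo-4,6-bis(methoxymethoxy)phenyl]-2-[5-(methoxymethoxy)-2,2-dimethyl-2H-chromen-8-yl]ethan-1-ol F9. Dess–Martin periodinane buffered with NaHCO3 oxidises F9 to the deoxybenzoin 1-[2-bromo-4,6-bis(methoxymethoxy)phenyl]-2-[5-(methoxymethoxy)-2,2-dimethyl-2H-chromen-8-yl]ethan-1-one F10. Claisen formylation of F10 with ethyl formate and NaH in THF, followed by careful acidification, gives 15.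

**Step 5.** Acid may cleave the aryl acetal or hydrate the chromene double bond before the enol ether is consumed, and the electron-rich arylacetaldehyde can undergo acid-catalysed self-aldol condensation.

The fallback uses no acid. It sets out from 5 and comes back at 7. Methylenation of 5 with Ph3P=CH2 gives 8-ethenyl-5-(methoxymethoxy)-2,2-dimethyl-2H-chromene F11. 9-BBN hydroborates the terminal vinyl group far faster than the cis-disubstituted ring alkene, and oxidation with NaOH/H2O2 gives 2-[5-(methoxymethoxy)-2,2-dimethyl-2H-chromen-8-yl]ethan-1-ol F12. Dess–Martin periodinane oxidises F12 to 7.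

**Step 12.** Under protic acid the chromene may add methanol or water across C3''=C4'', or oligomerise through the benzylic cation, before the last acetal has gone.

The fallback replaces Brønsted-acid solvolysis by a buffered silyl transfer. It sets out from 16 and comes back at 17. TMSOTf with 2,2'-bipyridyl in CH2Cl2 converts the three aryl MOM ethers into aryl silyl ethers, giving 3-[2,2-dimethyl-5-(trimethylsilyloxy)-2H-chromen-8-yl]-5,7-bis(trimethylsilyloxy)-4H-chromen-4-one F13. Water at neutral pH then hydrolyses F13 to 17.

## Further compounds

F1 | step 11 | 2,4,6-trihydroxybenzaldehyde (purchased) | O=Cc1c(O)cc(O)cc1O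
F2 | step 11 | 2,4,6-tris(methoxymethoxy)benzaldehyde | O=Cc1c(OCOC)cc(OCOC)cc1OCOC
F3 | step 11 | 2,4,6-tris(methoxymethoxy)benzoic acid | OC(=O)c1c(OCOC)cc(OCOC)cc1OCOC
F4 | step 11 | 2,4,6-tris(methoxymethoxy)benzoyl chloride | ClC(=O)c1c(OCOC)cc(OCOC)cc1OCOC
F5 | step 11 | 2-[5-(methoxymethoxy)-2,2-dimethyl-2H-chromen-8-yl]-3-(pyrrolidin-1-yl)-1-[2,4,6-tris(methoxymethoxy)phenyl]prop-2-en-1-one | O=C(c1c(OCOC)cc(OCOC)cc1OCOC)C(=CN1CCCC1)c1ccc(OCOC)c2C=CC(C)(C)Oc12
F6 | step 10 | [5-(methoxymethoxy)-2,2-dimethyl-2H-chromen-8-yl]methanol | OCc1ccc(OCOC)c2C=CC(C)(C)Oc12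
F7 | step 10 | 8-(chloromethyl)-5-(methoxymethoxy)-2,2-dimethyl-2H-chromene | ClCc1ccc(OCOC)c2C=CC(C)(C)Oc12
F8 | step 10 | chloro{[5-(methoxymethoxy)-2,2-dimethyl-2H-chromen-8-yl]methyl}zinc | Cl[Zn]Cc1ccc(OCOC)c2C=CC(C)(C)Oc12
F9 | step 10 | racemic 1-[2-bromo-4,6-bis(methoxymethoxy)phenyl]-2-[5-(methoxymethoxy)-2,2-dimethyl-2H-chromen-8-yl]ethan-1-ol | OC(Cc1ccc(OCOC)c2C=CC(C)(C)Oc12)c1c(Br)cc(OCOC)cc1OCOC
F10 | step 10 | 1-[2-bromo-4,6-bis(methoxymethoxy)phenyl]-2-[5-(methoxymethoxy)-2,2-dimethyl-2H-chromen-8-yl]ethan-1-one | O=C(Cc1ccc(OCOC)c2C=CC(C)(C)Oc12)c1c(Br)cc(OCOC)cc1OCOC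
F11 | step 5 | 8-ethenyl-5-(methoxymethoxy)-2,2-dimethyl-2H-chromene | C=Cc1ccc(OCOC)c2C=CC(C)(C)Oc12
F12 | step 5 | 2-[5-(methoxymethoxy)-2,2-dimethyl-2H-chromen-8-yl]ethan-1-ol | OCCc1ccc(OCOC)c2C=CC(C)(C)Oc12
F13 | step 12 | 3-[2,2-dimethyl-5-(trimethylsilyloxy)-2H-chromen-8-yl]-5,7-bis(trimethylsilyloxy)-4H-chromen-4-one | O=c1c(-c2ccc(O[Si](C)(C)C)c3C=CC(C)(C)Oc23)coc2cc(O[Si](C)(C)C)cc(O[Si](C)(C)C)c12
A1 | alternative 1 | 5,7-bis(benzyloxy)-3-[2-hydroxy-3-(3-methylbut-2-en-1-yl)-4-(triisopropylsilyloxy)phenyl]-4H-chromen-4-one | O=c1c(-c2ccc(O[Si](C(C)C)(C(C)C)C(C)C)c(CC=C(C)C)c2O)coc2cc(OCc3ccccc3)cc(OCc3ccccc3)c12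
A2 | alternative 1 | 5,7-bis(benzyloxy)-3-[(E)-4-diazo-3-oxobut-1-en-1-yl]-4H-chromen-4-one | [N-]=[N+]=CC(=O)/C=C/c1coc2cc(OCc3ccccc3)cc(OCc3ccccc3)c2c1=O
A3 | alternative 1 | triisopropyl[(5-methylhex-4-en-1-yn-1-yl)oxy]silane | CC(C)=CCC#CO[Si](C(C)C)(C(C)C)C(C)C
A4 | alternative 2 | 3-(5-hydroxy-2,2-dimethylchroman-8-yl)-5,7-bis(methoxymethoxy)-4H-chromen-4-one | O=c1c(-c2ccc(O)c3CCC(C)(C)Oc23)coc2cc(OCOC)cc(OCOC)c12
A5 | alternative 2 | racemic 3-[3-(3-hydroxy-3-methylbutyl)-1-methoxy-4-oxocyclohexa-2,5-dien-1-yl]-5,7-bis(methoxymethoxy)-4H-chromen-4-one | COC1(C=CC(=O)C(CCC(C)(C)O)=C1)c1coc2cc(OCOC)cc(OCOC)c2c1=O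
A6 | alternative 2 | 3-[4-hydroxy-3-(3-hydroxy-3-methylbutyl)phenyl]-5,7-bis(methoxymethoxy)-4H-chromen-4-one | O=c1c(-c2ccc(O)c(CCC(C)(C)O)c2)coc2cc(OCOC)cc(OCOC)c12
A7 | alternative 3 | 5-hydroxy-7-(methoxymethoxy)-3-[5-(methoxymethoxy)-2,2-dimethyl-2H-chromen-8-yl]-4H-chromen-4-one | O=c1c(-c2ccc(OCOC)c3C=CC(C)(C)Oc23)coc2cc(OCOC)cc(O)c12
A8 | alternative 3 | 5-hydroxy-7-(methoxymethoxy)-3-{4-(methoxymethoxy)-2-[(2-methylbut-3-yn-2-yl)oxy]phenyl}-4H-chromen-4-one | O=c1c(-c2ccc(OCOC)cc2OC(C)(C)C#C)coc2cc(OCOC)cc(O)c12
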